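## Structural features

The target 26 is a C40 carotenoid with one carbocycle, the six-membered β ring (C1–C6), and an open ψ end. The ring C5=C6 bond and ten chain double bonds (C7 to C5') form one all-E conjugated undecaene; the C1'=C2' bond at the far end is isolated. The ring carries a gem-dimethyl group at C1, a methyl at C5 and two adjacent secondary carbinols at C3 and C4. Both are R, the hydroxyls are trans, and they are the only stereocentres. C4 is allylic to C5=C6 and through it to the whole polyene, so its C–O bond ionises easily under acid (loss of water, retro shift of the double bonds, epimerisation). The polyene itself is sensitive to light, oxygen, acid and E/Z scrambling. The real difficulty is not the chain, which comes from standard C15, C10 and C15 units, but the trans-3,4-diol: C4 has to be set relative to C3 beside a tetrasubstituted alkene and must then survive every later step. The key step exploits the 1,3 relationship of O4 to C6 across the C5=C6 bond. A tertiary C6 carbinol with a C4=C5 bond is the allylic isomer of the C4 carbinol, and it is simply the 1,2-adduct of a C7 acetylide to the C6 carbonyl of a ketoisophorone-derived ring that already holds O3.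

## Logic of the disconnections

26 from 25. The two O–Si bonds at O3 and O4 are cut last. The free allylic diol should not meet carbanions, Mitsunobu reagents or acid, so it stays masked until the end. The gain is a final step that is a simple fluoride cleavage. The demand is that the deprotection neither ionises C4–O nor disturbs the polyene.

25 from 15 and 22. The C11=C12 double bond is cut. This divides C40 into a small chiral C15 ring unit and an achiral C25 polyenal, at a disubstituted bond whose hindered Z isomer can be corrected thermally. All stereochemistry is then confined to the small fragment. The forward olefination must run in base without expelling the O4 substituent from the delocalised carbanion, and must end with E geometry.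

22 from 19 and 18, then 18 from 17 and 17 from 16. The C11'=C12' bond is cut, then the C11'–P bond with an allylic shift, then the C9'–vinyl bond. This reduces the C25 aldehyde to two commercial chain units and one vinyl group. The demands are mono-olefination of a symmetrical dialdehyde and E geometry at C9' and C11'.

15 from 14 and 14 from 13. The S=O bonds and then the C11–S bond are cut. A primary allylic alcohol becomes the sulfone in two neutral steps. Substitution must occur at C11 without allylic shift, and oxidation at sulfur only.

13 from 11 (through 12), and 11 from 10. The C7–H and C8–H bonds of the E alkene are traced back to the C7≡C8 alkyne, and the O11–Si and O4–Si bonds are adjusted. The alkyne is what the key step needs on C6, so it must be removed afterwards. The demand is a stereospecific trans semireduction that does not rely on a directing hydroxyl, because O11 lies on the far side of the E C9=C10 bond.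

10 from 7. The C4–O bond is cut and the oxygen is reconnected to C6, with the double bond moved to C4=C5. The secondary allylic stereocentre becomes a tertiary carbinol that is made by carbonyl addition, and C4 then takes its configuration from C6. The forward step must be suprafacial, must not ionise, and must have its equilibrium on the conjugated side.

7 from 3 and 6 (from 5 and 4), and 3 from 2 and 1. The C6–C7 bond is cut, giving a C9 ring enone and a C6 enyne. Then the O3–Si bond and the C3–H bond are cut, back to the achiral ene-dione. The demands are face selectivity in the acetylide addition (hydroxyl trans to O3) and an enantioselective reduction of the unhindered carbonyl.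

## Other disconnections considered

Alternative 1: The cut removes both ring C–O bonds at once and traces O3 and O4 back to the cis C3=C4 bond of safranal A2. In the forward direction NaOCl and chloro[N,N'-bis(3,5-di-tert-butylsalicylidene)cyclohexane-1,2-diaminato]manganese (trivalent manganese) would transfer oxygen to one face of that bond to give the oxide A1. An oxygen nucleophile opening the oxirane at the allylic C4 with inversion would then give the trans-diol aldehyde A3.
- In favour: A2 is a cheap achiral ring aldehyde that already holds C1–C7. A cis-disubstituted conjugated ring alkene is the substrate class this catalyst handles best. The C3=C4 bond should react before the tetrasubstituted, aldehyde-conjugated C5=C6 bond.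
- Equal or better: the trans relationship follows from anti opening as rigorously as from the suprafacial shift of the chosen plan (equal). Both stereocentres come from one catalytic event on an achiral substrate, without a stoichiometric chiral reagent or a relay through C6 (better).
- Against: the reacting alkene is vinylogously deactivated by the aldehyde, so enantioselectivity and rate are uncertain, and hypochlorite may oxidise the aldehyde. The opening at C4 is opposed electronically by the aldehyde at the other end of C5=C6 and sterically by the C5 methyl, so attack at C3 or base-induced eliminative opening through the C5-methyl dienolate may compete.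
- Step economy: the chain from C8 onwards must still be built on A3, with an ionisable C4–O bond conjugated to a carbonyl, whereas the acetylide of the chosen plan brings C7–C11 in the step that makes the C6 carbinol. The alternative is shorter to a ring block and longer to a C15 unit.
- Mechanism: it needs two intermolecular selective events (face, then regiochemistry), where the chosen plan needs one intramolecular shift whose facial outcome cannot vary.

Alternative 2: The cut is the C3–O bond together with the C4–H bond. The C3 hydroxyl is added to the C3=C4 bond of the silyl dienol ether A5, which would come from the achiral 4-oxo ring pivalate A6 by enolisation towards C3. In the forward direction IpcBH2 would place boron on C3 and hydrogen on C4 on the same face. NaBO3 would replace boron by hydroxyl with retention and give A4.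
- In favour: boron goes to the carbon β to the silyloxy group, and syn addition puts H4 and O3 on one face, so O3 ends trans to O4 by mechanism.
- Equal or better: the relative control is as secure as in the chosen plan (equal). The C4–O bond is never broken, so no allyl cation can form (better). A4 arrives with the two oxygens already differentiated (better).
- Against: the absolute configuration rests on a stoichiometric chiral borane acting on a trisubstituted, electron-rich enol ether inside a diene. The facial selectivity for this class is uncertain, whereas the chosen plan takes its enantiopurity from a catalytic ketone reduction and passes it on. β-Silyloxy organoboranes can eliminate, which would remove O4. Addition across the diene is a further leak.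
- Step economy: A4 holds only C7 of the chain, as an ester. Deacylation, oxidation and construction of C8–C11 are still needed before the stage of 13. The ring block comes sooner, the C15 unit later.

Alternative 3: The cut is in the chain, far from the stereocentres: the C14'–C15' single bond and the C13'–CH3 bond. It divides the molecule into the ring-bearing pentaenyl iodide A9 and the acyclic C18 enyne A8. In the forward direction AlMe3 with catalytic Cp2ZrCl2 (tetravalent zirconium) would add methyl and aluminium syn across the terminal alkyne of A8, with methyl going to C13'. After exchange with ZnCl2 the alkenylzinc would couple with A9 under Pd(PPh3)4 (zerovalent palladium) with retention at both carbons. The product A7 is the same compound as 25.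
- Better: the geometry at the junction is set by stereospecific steps, so no E/Z mixture and no isomerisation are expected, unlike the olefinations at C11=C12 and C11'=C12' of the chosen plan. No carbanion is conjugated with the C4–O bond.
- Against: the cut does nothing for the ring stereochemistry, so it must be combined with a ring strategy such as the chosen key step. A9 requires ten more chain carbons and an E-iodoalkene terminus to be built on the chiral ring unit, which lengthens the linear sequence on the valuable material. A8 needs its own multi-step preparation. AlMe3 is a strong Lewis acid towards a polyenyne, and polyenyl iodides are light-sensitive.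
- Comparison: the two plans are complementary in structure. The chosen plan reaches C40 from three commercial chain units in fewer operations and accepts one thermal correction of a hindered cis bond in return.

Key step: step 5

Remarks on the chemistry (assumptions, one line each):
- Carotenoid numbering is used for ring and chain positions; 26 is (3R,4R) with the hydroxyls trans.
- O11 is carried as a triethylsilyl ether and O3 as a tert-butyldimethylsilyl ether, so that O11 can be released later without relying on rate differences between like silyl ethers.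
- The alkyne is reduced by trans-hydrosilylation and protodesilylation, not by NaAlH2(OCH2CH2OCH3)2: an aluminate on O11 lies trans to the alkyne across the E C9=C10 bond and could deliver hydride only to C10, the conjugate mode that leads to an allene.
- Pseudoionone 16 is used as the (3E,5E) isomer drawn, separated from the 5Z isomer if the commercial material is a mixture.
- The C18 fragment A8 of alternative 3 holds four conjugated double bonds and the isolated C1'=C2' bond, so it is strictly a pentaenyne.
- In step 1 the ligand antipode is chosen to give the R carbinol; the mirror-image catalyst is used if the sense of induction is opposite to the model.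

## Route

Step 1
Reactants: 1 ketoisophorone (2,6,6-trimethylcyclohex-2-ene-1,4-dione)
Product: 2 (4R)-4-hydroxy-2,6,6-trimethylcyclohex-2-en-1-one
Conditions: RuCl[(R,R)-TsDPEN](p-cymene) (divalent ruthenium, 0.5 mol %), KOH (cat.), iPrOH, rt
Reagents that add atoms: none
Why: Noyori-type asymmetric transfer hydrogenation; only the C4 carbonyl is accessible, because the other is flanked by the gem-dimethyl carbon and the methyl-bearing alkene carbon. The alkenyl and CH2 flanks are differentiated like aryl and alkyl in the usual model, so the (R,R)-ligand should deliver hydride to the face that gives the R carbinol.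

Step 2
Reactants: 2 (4R)-4-hydroxy-2,6,6-trimethylcyclohex-2-en-1-one
Product: 3 (4R)-4-[tert-butyl(dimethyl)silyl]oxy-2,6,6-trimethylcyclohex-2-en-1-one
Conditions: TBSCl, imidazole, DMF, rt
Reagents that add atoms: tert-butyldimethylsilyl chloride (TBSCl), SMILES CC(C)(C)[Si](C)(C)Cl
Why: Imidazole-promoted silylation of a secondary alcohol; no base strong enough to enolise towards the carbinol carbon is present, so the stereocentre is kept.

Step 3
Reactants: 4 (2E)-3-methylpent-2-en-4-yn-1-ol
Product: 5 triethyl{[(2E)-3-methylpent-2-en-4-yn-1-yl]oxy}silane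
Conditions: TESCl, imidazole, CH2Cl2, 0 °C
Reagents that add atoms: chlorotriethylsilane (TESCl), SMILES CC[Si](Cl)(CC)CC
Why: Silylation of the primary alcohol leaves the alkyne C–H as the only acidic site; the triethylsilyl ether is far more labile than the ring silyl ethers and can be removed selectively in step 7.

Step 4
Reactants: 5 triethyl{[(2E)-3-methylpent-2-en-4-yn-1-yl]oxy}silane; 3 (4R)-4-[tert-butyl(dimethyl)silyl]oxy-2,6,6-trimethylcyclohex-2-en-1-one
Product: 7 (1R,4R)-4-[tert-butyl(dimethyl)silyl]oxy-2,6,6-trimethyl-1-[(3E)-3-methyl-5-(triethylsilyloxy)pent-3-en-1-yn-1-yl]cyclohex-2-en-1-ol, via lithium acetylide 6 (not isolated)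
Conditions: n-BuLi, THF, −78 °C; then 3, −78 → −20 °C; aq NH4Cl
Reagents that add atoms: none
Why: 1,2-Addition of a lithium acetylide to an enone carbonyl. In the half-chair of 3 the O3 silyl ether is pseudoequatorial (pseudoaxial it would be 1,3-diaxial to a C1 methyl) and the axial C1 methyl shields one carbonyl face. The small linear nucleophile therefore enters axially on the other face, so the alkynyl group ends cis and the new hydroxyl trans to O3 (6R in carotenoid numbering).

Step 5
Reactants: 7 (1R,4R)-4-[tert-butyl(dimethyl)silyl]oxy-2,6,6-trimethyl-1-[(3E)-3-methyl-5-(triethylsilyloxy)pent-3-en-1-yn-1-yl]cyclohex-2-en-1-ol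
Product: 10 (1R,6R)-6-[tert-butyl(dimethyl)silyl]oxy-2,4,4-trimethyl-3-[(3E)-3-methyl-5-(triethylsilyloxy)pent-3-en-1-yn-1-yl]cyclohex-2-en-1-ol, via tertiary perrhenate ester 8 (not isolated), via secondary perrhenate ester 9 (not isolated)
Conditions: Ph3SiOReO3 (heptavalent rhenium, 2 mol %), Et2O, −50 → 0 °C; Et3N quench
Reagents that add atoms: none
Why: Ph3SiOReO3 exchanges onto the tertiary hydroxyl to give 8, which undergoes a [3,3]-sigmatropic shift through a six-membered cyclic transition state in which a rhenium-bound oxygen bonds to C4 as the C6–O bond breaks; alcoholysis of 9 by more 7 releases 10 and returns the catalyst. The closest known reaction type is the rhenium-oxo catalysed 1,3-isomerisation of allylic alcohols, including tertiary cyclohexenols that move into conjugation. No ring is closed; one C–O bond is formed and C4 becomes a stereocentre as C6 ceases to be one. Because C4, C5 and C6 are locked in the ring, the oxygen can only cross one face of the allyl unit, so the C6 configuration (oxygen anti to O3) is copied to C4 and the 3,4-trans relationship follows. In the reacting conformer the C6–O bond is pseudoaxial and the O3 silyl ether is pseudoaxial on the opposite face, so it does not obstruct the migrating group. The equilibrium should lie on the side of 10 because the new double bond is tetrasubstituted and conjugated with the C7≡C8–C9=C10 enyne. The step needs the allylic shift to outrun the propargylic shift of the same ester (Meyer–Schuster path) and ionisation to the allyl cation; the ring-held allyl unit reaches the cyclic transition state far more easily than the linear alkyne, and the electron-poor sp substituent on C6, the ether solvent, the low temperature and the absence of protic acid keep ionisation slow. The silyl ethers at O3 and O11 do not exchange onto rhenium, so the primary allylic position and the C9=C10 geometry are untouched.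

Step 6
Reactants: 10 (1R,6R)-6-[tert-butyl(dimethyl)silyl]oxy-2,4,4-trimethyl-3-[(3E)-3-methyl-5-(triethylsilyloxy)pent-3-en-1-yn-1-yl]cyclohex-2-en-1-ol
Product: 11 triethyl{[(2E)-5-{(3R,4R)-3,4-bis[tert-butyl(dimethyl)silyloxy]-2,6,6-trimethylcyclohex-1-en-1-yl}-3-methylpent-2-en-4-yn-1-yl]oxy}silane
Conditions: TBSOTf, 2,6-lutidine, CH2Cl2, −78 → 0 °C
Reagents that add atoms: tert-butyldimethylsilyl trifluoromethanesulfonate (TBSOTf), SMILES CC(C)(C)[Si](C)(C)OS(=O)(=O)C(F)(F)F
Why: Silylation of a hindered secondary allylic alcohol with a silyl triflate and a hindered pyridine base at low temperature; the base prevents acid-promoted ionisation of C4–O and the configuration is untouched.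

Step 7
Reactants: 11 triethyl{[(2E)-5-{(3R,4R)-3,4-bis[tert-butyl(dimethyl)silyloxy]-2,6,6-trimethylcyclohex-1-en-1-yl}-3-methylpent-2-en-4-yn-1-yl]oxy}silane
Product: 13 (2E,4E)-5-{(3R,4R)-3,4-bis[tert-butyl(dimethyl)silyloxy]-2,6,6-trimethylcyclohex-1-en-1-yl}-3-methylpenta-2,4-dien-1-ol, via C8 alkenylsilane 12 (not isolated)
Conditions: [(C5Me5)Ru(MeCN)3]PF6 (divalent ruthenium, 5 mol %), BnMe2SiH, CH2Cl2, 0 °C → rt; then Bu4NF, THF, 0 °C
Reagents that add atoms: none
Why: Cationic ruthenium-catalysed hydrosilylation adds H and Si trans across an alkyne, conjugated enynes included, so the two carbon substituents end up E whichever alkyne carbon takes silicon (12 is drawn as the C8 regioisomer; the C7 isomer converges). Fluoride then replaces the alkenyl C–Si bond by C–H with retention and cleaves the primary Et3Si–O bond in the same operation. The two hindered, vicinal secondary silyl ethers should survive at 0 °C.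

Step 8
Reactants: 13 (2E,4E)-5-{(3R,4R)-3,4-bis[tert-butyl(dimethyl)silyloxy]-2,6,6-trimethylcyclohex-1-en-1-yl}-3-methylpenta-2,4-dien-1-ol
Product: 14 2-{[(2E,4E)-5-{(3R,4R)-3,4-bis[tert-butyl(dimethyl)silyloxy]-2,6,6-trimethylcyclohex-1-en-1-yl}-3-methylpenta-2,4-dien-1-yl]sulfanyl}-1,3-benzothiazole
Conditions: 2-mercaptobenzothiazole, PPh3, DIAD, THF, 0 °C
Reagents that add atoms: 2-mercaptobenzothiazole, SMILES Sc1nc2ccccc2s1
Why: Mitsunobu thioetherification; the acidic heteroaryl thiol displaces the activated primary allylic oxygen by SN2, so the position and geometry of the double bonds are kept.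

Step 9
Reactants: 14 2-{[(2E,4E)-5-{(3R,4R)-3,4-bis[tert-butyl(dimethyl)silyloxy]-2,6,6-trimethylcyclohex-1-en-1-yl}-3-methylpenta-2,4-dien-1-yl]sulfanyl}-1,3-benzothiazole
Product: 15 2-{[(2E,4E)-5-{(3R,4R)-3,4-bis[tert-butyl(dimethyl)silyloxy]-2,6,6-trimethylcyclohex-1-en-1-yl}-3-methylpenta-2,4-dien-1-yl]sulfonyl}-1,3-benzothiazole
Conditions: (NH4)6Mo7O24·4H2O (hexavalent molybdenum, 10 mol %), 30% H2O2, EtOH, 0 °C → rt
Reagents that add atoms: hydrogen peroxide, SMILES OO
Why: Molybdenum-peroxo catalysed oxidation of a sulfide to the sulfone; sulfur is far more nucleophilic towards the peroxo complex than the conjugated triene, and the silyl ethers are inert.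

Step 10
Reactants: 16 pseudoionone ((3E,5E)-6,10-dimethylundeca-3,5,9-trien-2-one)
Product: 17 (4E,6E)-3,7,11-trimethyldodeca-1,4,6,10-tetraen-3-ol (racemic)
Conditions: CH2=CHMgBr, THF, −20 → 0 °C; aq NH4Cl
Reagents that add atoms: vinylmagnesium bromide (CH2=CHMgBr), SMILES C=C[Mg]Br
Why: Grignard 1,2-addition to the dienone carbonyl, as with ionone-type ketones; the new stereocentre is racemic and is destroyed in step 11.

Step 11
Reactants: 17 (4E,6E)-3,7,11-trimethyldodeca-1,4,6,10-tetraen-3-ol (racemic)
Product: 18 triphenyl[(2E,4E,6E)-3,7,11-trimethyldodeca-2,4,6,10-tetraen-1-yl]phosphonium bromide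
Conditions: PPh3·HBr, MeOH, 0 °C → rt; crystallise from EtOAc
Reagents that add atoms: triphenylphosphine hydrobromide (PPh3·HBr), SMILES Br.c1ccc(cc1)P(c1ccccc1)c1ccccc1
Why: Acid-mediated allylic substitution with transposition (SN1'): the bis-allylic tertiary carbinol ionises to a delocalised cation that PPh3 captures at the primary terminus, moving the double bond to C9'=C10'. The E salt is favoured on steric grounds and is purified by crystallisation.

Step 12
Reactants: 18 triphenyl[(2E,4E,6E)-3,7,11-trimethyldodeca-2,4,6,10-tetraen-1-yl]phosphonium bromide; 19 (2E,4E,6E)-2,7-dimethylocta-2,4,6-trienedial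
Product: 22 (2E,4E,6E,8E,10E,12E,14E)-2,7,11,15,19-pentamethylicosa-2,4,6,8,10,12,14,18-octaenal, via phosphorus ylide 20 (not isolated), via 11'Z aldehyde 21 (not isolated)
Conditions: 18 and NaOMe added slowly to 19 (3 equiv), MeOH/CH2Cl2, 0 °C → rt; then heptane, 80 °C
Reagents that add atoms: none
Why: Wittig olefination of one aldehyde group of the symmetrical dialdehyde by the semi-stabilised allylic ylide; excess 19 and slow addition favour mono-olefination, and the product enal is less electrophilic than 19. The 11'Z part of the expected E/Z mixture is a hindered cis bond and is isomerised thermally.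

Step 13
Reactants: 15 2-{[(2E,4E)-5-{(3R,4R)-3,4-bis[tert-butyl(dimethyl)silyloxy]-2,6,6-trimethylcyclohex-1-en-1-yl}-3-methylpenta-2,4-dien-1-yl]sulfonyl}-1,3-benzothiazole; 22 (2E,4E,6E,8E,10E,12E,14E)-2,7,11,15,19-pentamethylicosa-2,4,6,8,10,12,14,18-octaenal
Product: 25 (3R,4R)-3,4-bis[tert-butyl(dimethyl)silyloxy]-β,ψ-carotene, via sodium sulfonyl carbanion 23 (not isolated), via 11Z bis-silyl ether 24 (not isolated)
Conditions: NaN(SiMe3)2 added to 15 + 22, THF, −78 °C → rt; then heptane, 80 °C, dark
Reagents that add atoms: none
Why: Julia–Kocienski olefination: the sulfonyl carbanion adds to the aldehyde, the alkoxide attacks the benzothiazole carbon (Smiles rearrangement), and SO2 and the benzothiazolone anion leave, forming C11=C12. Generating the anion in the presence of 22 at −78 °C lets addition outrun vinylogous loss of the O4 silyloxy group. The new bond is expected as an E/Z mixture; 11Z is a hindered cis bond that isomerises on gentle heating while the other double bonds keep their geometry.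

Step 14
Reactants: 25 (3R,4R)-3,4-bis[tert-butyl(dimethyl)silyloxy]-β,ψ-carotene
Product: 26 (3R,4R)-β,ψ-carotene-3,4-diol
Conditions: Bu4NF, THF, 0 °C → rt, dark, argon
Reagents that add atoms: none
Why: Fluoride cleavage of both Si–O bonds under non-acidic conditions, so the allylic C4–O bond is not ionised and the polyene geometry and both stereocentres are untouched.

## Compound list

1 | ketoisophorone (2,6,6-trimethylcyclohex-2-ene-1,4-dione) | CC1=CC(=O)CC(C)(C)C1=O | starting material
2 | (4R)-4-hydroxy-2,6,6-trimethylcyclohex-2-en-1-one | CC1=C[C@H](O)CC(C)(C)C1=O | intermediate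
3 | (4R)-4-[tert-butyl(dimethyl)silyl]oxy-2,6,6-trimethylcyclohex-2-en-1-one | CC1=C[C@H](O[Si](C)(C)C(C)(C)C)CC(C)(C)C1=O | intermediate
4 | (2E)-3-methylpent-2-en-4-yn-1-ol | C#C/C(C)=C/CO | starting material
5 | triethyl{[(2E)-3-methylpent-2-en-4-yn-1-yl]oxy}silane | C#C/C(C)=C/CO[Si](CC)(CC)CC | intermediate
6 | lithium acetylide of 5 (lithium on the terminal alkyne carbon, C7) | [Li]C#C/C(C)=C/CO[Si](CC)(CC)CC | intermediate
7 | (1R,4R)-4-[tert-butyl(dimethyl)silyl]oxy-2,6,6-trimethyl-1-[(3E)-3-methyl-5-(triethylsilyloxy)pent-3-en-1-yn-1-yl]cyclohex-2-en-1-ol (tertiary C6 carbinol, hydroxyl trans to O3) | CC1=C[C@H](O[Si](C)(C)C(C)(C)C)CC(C)(C)[C@]1(O)C#C/C(C)=C/CO[Si](CC)(CC)CC | intermediate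
8 | perrhenate ester of 7 at the tertiary C6 oxygen | CC1=C[C@H](O[Si](C)(C)C(C)(C)C)CC(C)(C)[C@]1(O[Re](=O)(=O)=O)C#C/C(C)=C/CO[Si](CC)(CC)CC | intermediate
9 | perrhenate ester of 10 at the C4 oxygen | C1(C#C/C(C)=C/CO[Si](CC)(CC)CC)=C(C)[C@@H](O[Re](=O)(=O)=O)[C@H](O[Si](C)(C)C(C)(C)C)CC1(C)C | intermediate
10 | (1R,6R)-6-[tert-butyl(dimethyl)silyl]oxy-2,4,4-trimethyl-3-[(3E)-3-methyl-5-(triethylsilyloxy)pent-3-en-1-yn-1-yl]cyclohex-2-en-1-ol (free C4 hydroxyl trans to O3) | C1(C#C/C(C)=C/CO[Si](CC)(CC)CC)=C(C)[C@@H](O)[C@H](O[Si](C)(C)C(C)(C)C)CC1(C)C | intermediate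
11 | triethyl{[(2E)-5-{(3R,4R)-3,4-bis[tert-butyl(dimethyl)silyloxy]-2,6,6-trimethylcyclohex-1-en-1-yl}-3-methylpent-2-en-4-yn-1-yl]oxy}silane | C1(C#C/C(C)=C/CO[Si](CC)(CC)CC)=C(C)[C@@H](O[Si](C)(C)C(C)(C)C)[C@H](O[Si](C)(C)C(C)(C)C)CC1(C)C | intermediate
12 | benzyl[(1Z,3E)-1-{(3R,4R)-3,4-bis[tert-butyl(dimethyl)silyloxy]-2,6,6-trimethylcyclohex-1-en-1-yl}-3-methyl-5-(triethylsilyloxy)penta-1,3-dien-2-yl]dimethylsilane | C1(/C=C(\[Si](C)(C)Cc2ccccc2)/C(C)=C/CO[Si](CC)(CC)CC)=C(C)[C@@H](O[Si](C)(C)C(C)(C)C)[C@H](O[Si](C)(C)C(C)(C)C)CC1(C)C | intermediate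
13 | (2E,4E)-5-{(3R,4R)-3,4-bis[tert-butyl(dimethyl)silyloxy]-2,6,6-trimethylcyclohex-1-en-1-yl}-3-methylpenta-2,4-dien-1-ol | C1(/C=C/C(C)=C/CO)=C(C)[C@@H](O[Si](C)(C)C(C)(C)C)[C@H](O[Si](C)(C)C(C)(C)C)CC1(C)C | intermediate
14 | 2-{[(2E,4E)-5-{(3R,4R)-3,4-bis[tert-butyl(dimethyl)silyloxy]-2,6,6-trimethylcyclohex-1-en-1-yl}-3-methylpenta-2,4-dien-1-yl]sulfanyl}-1,3-benzothiazole | C1(/C=C/C(C)=C/CSc2nc3ccccc3s2)=C(C)[C@@H](O[Si](C)(C)C(C)(C)C)[C@H](O[Si](C)(C)C(C)(C)C)CC1(C)C | intermediate
15 | 2-{[(2E,4E)-5-{(3R,4R)-3,4-bis[tert-butyl(dimethyl)silyloxy]-2,6,6-trimethylcyclohex-1-en-1-yl}-3-methylpenta-2,4-dien-1-yl]sulfonyl}-1,3-benzothiazole | C1(/C=C/C(C)=C/CS(=O)(=O)c2nc3ccccc3s2)=C(C)[C@@H](O[Si](C)(C)C(C)(C)C)[C@H](O[Si](C)(C)C(C)(C)C)CC1(C)C | intermediate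
16 | pseudoionone ((3E,5E)-6,10-dimethylundeca-3,5,9-trien-2-one) | CC(=O)/C=C/C=C(C)/CCC=C(C)C | starting material
17 | (4E,6E)-3,7,11-trimethyldodeca-1,4,6,10-tetraen-3-ol (racemic) | C=CC(C)(O)/C=C/C=C(C)/CCC=C(C)C | intermediate
18 | triphenyl[(2E,4E,6E)-3,7,11-trimethyldodeca-2,4,6,10-tetraen-1-yl]phosphonium bromide | CC(C)=CCC/C(C)=C/C=C/C(C)=C/C[P+](c1ccccc1)(c1ccccc1)c1ccccc1.[Br-] | intermediate
19 | (2E,4E,6E)-2,7-dimethylocta-2,4,6-trienedial | O=C/C(C)=C/C=C/C=C(C)/C=O | starting material
20 | phosphorus ylide from 18 (triphenyl[(2E,4E,6E)-3,7,11-trimethyldodeca-2,4,6,10-tetraen-1-ylidene]phosphorane) | CC(C)=CCC/C(C)=C/C=C/C(C)=C/C=P(c1ccccc1)(c1ccccc1)c1ccccc1 | intermediate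
21 | (2E,4E,6E,8Z,10E,12E,14E)-2,7,11,15,19-pentamethylicosa-2,4,6,8,10,12,14,18-octaenal (11'Z isomer of 22) | CC(C)=CCC/C(C)=C/C=C/C(C)=C/C=C\C(C)=C\C=C\C=C(C)\C=O | intermediate
22 | (2E,4E,6E,8E,10E,12E,14E)-2,7,11,15,19-pentamethylicosa-2,4,6,8,10,12,14,18-octaenal (12'-apo-ψ-caroten-12'-al) | CC(C)=CCC/C(C)=C/C=C/C(C)=C/C=C/C(C)=C/C=C/C=C(C)/C=O | intermediate
23 | sodium salt of 15 deprotonated at C11 | C1(/C=C/C(C)=C/[CH-]S(=O)(=O)c2nc3ccccc3s2)=C(C)[C@@H](O[Si](C)(C)C(C)(C)C)[C@H](O[Si](C)(C)C(C)(C)C)CC1(C)C.[Na+] | intermediate
24 | (3R,4R,11Z)-3,4-bis[tert-butyl(dimethyl)silyloxy]-β,ψ-carotene | CC(C)=CCC/C(C)=C/C=C/C(C)=C/C=C/C(C)=C/C=C/C=C(C)/C=C\C=C(C)\C=C\C1=C(C)[C@@H](O[Si](C)(C)C(C)(C)C)[C@H](O[Si](C)(C)C(C)(C)C)CC1(C)C | intermediate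
25 | (3R,4R)-3,4-bis[tert-butyl(dimethyl)silyloxy]-β,ψ-carotene (all-E) | CC(C)=CCC/C(C)=C/C=C/C(C)=C/C=C/C(C)=C/C=C/C=C(C)/C=C/C=C(C)/C=C/C1=C(C)[C@@H](O[Si](C)(C)C(C)(C)C)[C@H](O[Si](C)(C)C(C)(C)C)CC1(C)C | intermediate
26 | (3R,4R)-β,ψ-carotene-3,4-diol (all-E) | CC(C)=CCC/C(C)=C/C=C/C(C)=C/C=C/C(C)=C/C=C/C=C(C)/C=C/C=C(C)/C=C/C1=C(C)[C@@H](O)[C@H](O)CC1(C)C | target

## Step count and least certain steps

Total: 14 steps. Longest linear sequence: 10 steps from 1 (steps 1, 2, 4, 5, 6, 7, 8, 9, 13, 14). Step 3 is a one-step side branch; steps 10–12 are a three-step branch to 22.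

Step 5 (key step). The perrhenate ester may ionise to the allyl cation, which would scramble C4 or eliminate towards a silyl dienol ether. The competing propargylic shift may lead to an enone, and conversion may stall if the equilibrium is less one-sided than expected. Fallback, from 7 to 10: oxidative 1,3-transposition with pyridinium chlorochromate, [C5H5NH][CrO3Cl] (hexavalent chromium), buffered with NaOAc in CH2Cl2, gives the 4-oxo enyne F1. Reduction with NaBH4 and CeCl3·7H2O in MeOH at −78 °C, hydride entering axially on the half-chair with O3 pseudoequatorial, should give the pseudoequatorial C4 alcohol trans to O3, which is 10. Here C4 is set from C3 and not from C6, so either C6 epimer can be used.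

Step 7. The hindered, doubly conjugated alkyne may hydrosilylate slowly or incompletely, and the ring silyl ethers may be partly lost during the fluoride treatment. Fallback, from 11 to 13: pyridinium p-toluenesulfonate in MeOH releases O11 and gives the enynol F2. Zinc dust activated with Cu(OAc)2 and AgNO3 in MeOH/H2O reduces the alkyne cis to the 7Z dienol F3. Catalytic I2 in hexane in daylight equilibrates the strained 7Z bond to 7E and gives 13.

Step 13. The olefination may give poor E/Z selectivity at C11=C12 with incomplete thermal correction. The delocalised carbanion may also expel the O4 silyloxy group (vinylogous elimination through C5). Fallback with reversed polarity, from 13 and 22 to 25: MnO2 in CH2Cl2 oxidises 13 to the trienal F4. NaBH4 reduces 22 to the C25 alcohol F5, PPh3·HBr in MeOH converts it into the C25 phosphonium bromide F6, and NaOMe gives the C25 ylide F7. Wittig reaction of F7 with F4 forms the same C11=C12 bond as a mixture of 24 and 25, and heating in heptane converts it to 25. The carbanion then sits on the fragment that has no leaving group.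

Step 4. Facial selectivity of the acetylide addition may be insufficient, or the acetylide may deprotonate the enone at the γ position (C3–H) and erode the stereocentre. Fallback, from 2 to 7: 2 is added to an excess of acetylide 6 in THF at −78 °C. The lithium alkoxide formed at O3 is expected to guide a second equivalent of 6 to its own face (alkoxide-directed addition), which gives the diol F8 with the alkynyl group cis to O3. Selective silylation of the secondary hydroxyl with TBSCl and imidazole gives 7.

Step 12. Double olefination of 19 may compete, and E/Z mixtures at C9' and C11' may lower the amount of usable aldehyde. Fallback, from 19 to 22: acetalisation of 19 with one equivalent of 2,2-dimethylpropane-1,3-diol and pyridinium p-toluenesulfonate gives the mono-acetal F9, with unreacted 19 recycled. Wittig reaction with ylide 20 and thermal isomerisation give the C25 acetal F10. Dilute aqueous H2SO4 in acetone releases 22.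

## Further compounds

F1 | step 5 | (6R)-6-[tert-butyl(dimethyl)silyl]oxy-2,4,4-trimethyl-3-[(3E)-3-methyl-5-(triethylsilyloxy)pent-3-en-1-yn-1-yl]cyclohex-2-en-1-one (4-oxo enyne) | C1(C#C/C(C)=C/CO[Si](CC)(CC)CC)=C(C)C(=O)[C@H](O[Si](C)(C)C(C)(C)C)CC1(C)C
F2 | step 7 | (2E)-5-{(3R,4R)-3,4-bis[tert-butyl(dimethyl)silyloxy]-2,6,6-trimethylcyclohex-1-en-1-yl}-3-methylpent-2-en-4-yn-1-ol (enynol) | C1(C#C/C(C)=C/CO)=C(C)[C@@H](O[Si](C)(C)C(C)(C)C)[C@H](O[Si](C)(C)C(C)(C)C)CC1(C)C
F3 | step 7 | (2E,4Z)-5-{(3R,4R)-3,4-bis[tert-butyl(dimethyl)silyloxy]-2,6,6-trimethylcyclohex-1-en-1-yl}-3-methylpenta-2,4-dien-1-ol (7Z dienol) | C1(/C=C\C(C)=C\CO)=C(C)[C@@H](O[Si](C)(C)C(C)(C)C)[C@H](O[Si](C)(C)C(C)(C)C)CC1(C)C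
F4 | step 13 | (2E,4E)-5-{(3R,4R)-3,4-bis[tert-butyl(dimethyl)silyloxy]-2,6,6-trimethylcyclohex-1-en-1-yl}-3-methylpenta-2,4-dienal (trienal) | C1(/C=C/C(C)=C/C=O)=C(C)[C@@H](O[Si](C)(C)C(C)(C)C)[C@H](O[Si](C)(C)C(C)(C)C)CC1(C)C
F5 | step 13 | (2E,4E,6E,8E,10E,12E,14E)-2,7,11,15,19-pentamethylicosa-2,4,6,8,10,12,14,18-octaen-1-ol (C25 alcohol) | CC(C)=CCC/C(C)=C/C=C/C(C)=C/C=C/C(C)=C/C=C/C=C(C)/CO
F6 | step 13 | [(2E,4E,6E,8E,10E,12E,14E)-2,7,11,15,19-pentamethylicosa-2,4,6,8,10,12,14,18-octaen-1-yl]triphenylphosphonium bromide (C25 phosphonium bromide) | CC(C)=CCC/C(C)=C/C=C/C(C)=C/C=C/C(C)=C/C=C/C=C(C)/C[P+](c1ccccc1)(c1ccccc1)c1ccccc1.[Br-]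
F7 | step 13 | ylide from F6 (C25 ylide) | CC(C)=CCC/C(C)=C/C=C/C(C)=C/C=C/C(C)=C/C=C/C=C(C)/C=P(c1ccccc1)(c1ccccc1)c1ccccc1
F8 | step 4 | (1R,4R)-2,6,6-trimethyl-1-[(3E)-3-methyl-5-(triethylsilyloxy)pent-3-en-1-yn-1-yl]cyclohex-2-ene-1,4-diol (diol) | CC1=C[C@H](O)CC(C)(C)[C@]1(O)C#C/C(C)=C/CO[Si](CC)(CC)CC
F9 | step 12 | (2E,4E,6E)-7-(5,5-dimethyl-1,3-dioxan-2-yl)-2-methylocta-2,4,6-trienal (mono-acetal of 19) | O=C/C(C)=C/C=C/C=C(C)/C1OCC(C)(C)CO1
F10 | step 12 | 5,5-dimethyl-1,3-dioxane acetal of 22 (C25 acetal) | CC(C)=CCC/C(C)=C/C=C/C(C)=C/C=C/C(C)=C/C=C/C=C(C)/C1OCC(C)(C)CO1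
A1 | alternative 1 | safranal 3,4-oxide, (3R,4S) in carotenoid numbering, oxirane oxygen on the face of the C3 hydroxyl of 26 | O=CC1=C(C)[C@@H]2O[C@@H]2CC1(C)C
A2 | alternative 1 | safranal (2,6,6-trimethylcyclohexa-1,3-diene-1-carbaldehyde) | O=CC1=C(C)C=CCC1(C)C
A3 | alternative 1 | (3R,4R)-3,4-dihydroxy-2,6,6-trimethylcyclohex-1-ene-1-carbaldehyde | O=CC1=C(C)[C@@H](O)[C@H](O)CC1(C)C
A4 | alternative 2 | [(3R,4R)-3-[tert-butyl(dimethyl)silyl]oxy-4-hydroxy-2,6,6-trimethylcyclohex-1-en-1-yl]methyl 2,2-dimethylpropanoate | CC(C)(C)C(=O)OCC1=C(C)[C@@H](O[Si](C)(C)C(C)(C)C)[C@H](O)CC1(C)C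
A5 | alternative 2 | [3-[tert-butyl(dimethyl)silyl]oxy-2,6,6-trimethylcyclohexa-1,3-dien-1-yl]methyl 2,2-dimethylpropanoate | CC(C)(C)C(=O)OCC1=C(C)C(O[Si](C)(C)C(C)(C)C)=CCC1(C)C
A6 | alternative 2 | (2,6,6-trimethyl-3-oxocyclohex-1-en-1-yl)methyl 2,2-dimethylpropanoate | CC(C)(C)C(=O)OCC1=C(C)C(=O)CCC1(C)C
A7 | alternative 3 | (3R,4R)-3,4-bis[tert-butyl(dimethyl)silyloxy]-β,ψ-carotene (identical with 25) | CC(C)=CCC/C(C)=C/C=C/C(C)=C/C=C/C(C)=C/C=C/C=C(C)/C=C/C=C(C)/C=C/C1=C(C)[C@@H](O[Si](C)(C)C(C)(C)C)[C@H](O[Si](C)(C)C(C)(C)C)CC1(C)C
A8 | alternative 3 | (3E,5E,7E,9E)-6,10,14-trimethylpentadeca-3,5,7,9,13-pentaen-1-yne | C#C/C=C/C=C(C)/C=C/C=C(C)/CCC=C(C)C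
A9 | alternative 3 | (1E,3E,5E,7E,9E)-1-iodo-3,7-dimethyl-10-{(3R,4R)-3,4-bis[tert-butyl(dimethyl)silyloxy]-2,6,6-trimethylcyclohex-1-en-1-yl}deca-1,3,5,7,9-pentaene, with iodine on C15' and methyls on C13 and C9 | I/C=C/C=C(C)/C=C/C=C(C)/C=C/C1=C(C)[C@@H](O[Si](C)(C)C(C)(C)C)[C@H](O[Si](C)(C)C(C)(C)C)CC1(C)C
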